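I wanted four things about a flask charged with substrate: the ratio of isomer of the product A to target at 0.80 s, at 10 s and at 2.0 min, and which of the two leads at the end.

| flask | substrate | remark | time |
|---|---|---|---|
| south-east | 0.13 mM | run made earlier |  |
| west | 0.30 mM | run made earlier |  |
| flask | 0.20 mM |  | 2.0 min |

| run | time / s | isomer of the product A / % | target / % |
|---|---|---|---|
| south-east | 10.0 | 26.6 | 5.6 |
| south-east | 30.0 | 62.4 | 9.8 |
| south-east | 60.0 | 76.4 | 13.1 |
| south-east | 80.0 | 79.5 | 14.6 |
| south-east | 120 | 77.9 | 17.8 |
| west | 25.0 | 54.4 | 9.8 |
| west | 50.0 | 75.8 | 12.7 |
| west | 80.0 | 81.6 | 16.3 |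
| west | 90.0 | 79.3 | 16.2 |
| west | 120 | 77.9 | 17.2 |

(readings scatter by 1 percentage point)

- ratio of isomer of the product A to target at 0.80 s
- ratio of isomer of the product A to target at 10 s
- ratio of isomer of the product A to target at 2.0 min
- which of isomer of the product A and target there is more of at 2.0 min

- what was read earlier has a scatter of 1 percentage point, one standard deviation

The earliest time asked lies well before the first reading, so that ratio turns on how late the isomer of the product A starts. At 80.0 s the runs read 79.5% and 81.6% of isomer of the product A despite their different charges, so I put the flask on the same curves, in fractions of the charge.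

The ratio read 5.83 at 60.0 s in the south-east run and 5.97 at 50.0 s in the west run. I took their mean, 5.90, as the late ratio s, which, with the two products taken to share the charge, puts my estimate of the ceiling of the isomer of the product A at 0.855 of the charge.

My first way used the ratio. With a delay τ, it should lie near s(1 − τ/t) once t is well past τ, and the south-east reading at 10.0 s gave 1.95 s.

My second way used the isomer of the product A by itself. I took the logarithm of its gap to the ceiling to fall on a straight line, and the south-east line through 10.0 s and 30.0 s starts at 2.04 s.

The west line gave 3.29 s, but I set it aside. Its second reading stood 9.7 percentage points under the ceiling, closer than the south-east 23 points, so the scatter of 1 point weighed more on it.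

The mean of the two ways, 1.99 s, is my delay: the mean lifetime of one first-order stage between substrate and isomer of the product A, the induction period of the curve. It is a reading and carries the scatter, and the two ways share the south-east reading at 10.0 s and s, so their closeness is no full check.

With the supply steady, r(t) = s[1 − (τ/t)(1 − exp(−t/τ))]. That gave me 1.04 at 0.80 s and 4.73 at 10 s. The two readings at 2.0 min averaged 4.45, which put isomer of the product A ahead of target.

The forecast gave 1.5, 4.9 and 4.45, with isomer of the product A ahead, and for the earliest figure it reasoned that “The early low value hints that the isomer forms with a lag of a few seconds through an intermediate”. My earliest figure was lower than its 1.5.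

The flask gave 1.04, 5.21 and 4.54, with isomer of the product A ahead, at 78.8% against 17.4%.

    target ⇌ isomer of the product B (K = 0.200, k = 0.0470 s⁻¹)
    target ⇌ isomer of the product A (K = 0.350, k = 2.70 × 10⁻⁴ s⁻¹)
    substrate ⇌ other conformer (K = 5.70, k = 0.0410 s⁻¹)
    substrate → target (k = 0.00720 s⁻¹)
    other conformer → isomer of the product A (k = 0.510 s⁻¹)

By its passing into isomer of the product A alone, the other conformer has a half-life of 1.4 s. At 0.0600 min, my delay of 1.99 s put the ratio at 3.17, and the flask held 7.45% of isomer of the product A and 2.24% of target. For the neighbour charged with 0.50 mM, the same delay gave 1.04 at 0.80 s, and that flask stood at 1.04.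

The data stem from a simulated flask on assumed constants, and the scatter is random.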